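**Plan**

- Retrosynthesis (flavanone numbering): O3, O5 and O3' are unmasked last. Ring C is then cut at C8a–O1 and C4–C4a in one stroke, giving a ring A aryne and a C2–C3–C4 silyloxy lactone. The lactone is cut at C2–C3 (aldol), and the aryne precursor is traced back through its C–Si, C–prenyl and O-substituents to 5-methoxyresorcinol.
- Enabling feature: C8a and C4a are neighbours in ring A, the first bound to O1 and the second to the acyl carbon C4. O1 and C4 stand 1,3 on the C2–C3–C4 chain, and C5 next to C4a carries oxygen. Ring A is therefore the adduct of a 3-oxygenated aryne that takes a nucleophile at C8a and an electrophile at C4a.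
- Forward: ring A is dressed first (MOM ether, carbamate, two ortho-metalations, triflate). The chain is made by an anti glycolate aldol and silylated. Ring C is closed last by a fluoride-triggered aryne annulation, and acid methanolysis frees the three hydroxyls.
- Stereochemistry: C3 and C2 are both set in the aldol under control of the (5S,6S)-butane-2,3-diacetal ring (attack anti to the axial methoxy group, closed chair transition state). The annulation forms no bond at either center. The diacetal ring is controller, O3 protection and acyl activator in one, and is taken out in steps 9 and 10.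

Key step: step 9

Assumption: (5S,6S)-5,6-dimethoxy-5,6-dimethyl-1,4-dioxan-2-one is taken as a catalogue compound, and the facial sense of its aldol (electrophile anti to the axial C5 methoxy group, substituent equatorial, hence 3R) is assigned from the chair model.

**Step 1**
Reactants: 1 5-methoxyresorcinol
Product: 2 3-methoxy-5-(methoxymethoxy)phenol
Conditions: MOMCl (1.0 equiv), i-Pr2NEt (1.2 equiv), CH2Cl2/THF, 0 °C to rt
Reagents that add atoms: chloromethyl methyl ether, COCCl
Why: Williamson-type O-alkylation of one of two equivalent phenols, which is statistical, so about one equivalent of reagent is used and recovered 1 and the bis-ether are recycled.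

**Step 2**
Reactants: 2 3-methoxy-5-(methoxymethoxy)phenol
Product: 3 3-methoxy-5-(methoxymethoxy)phenyl N-isopropylcarbamate
Conditions: i-PrNCO (1.5 equiv), Et3N (0.2 equiv), CH2Cl2, rt
Reagents that add atoms: isopropyl isocyanate, CC(C)N=C=O
Why: base-catalysed addition of the phenol to the isocyanate (carbamoylation) installs the strongest ortho-directing group of the ring in a form that can later be removed by E1cB cleavage.

**Step 3**
Reactants: 3 3-methoxy-5-(methoxymethoxy)phenyl N-isopropylcarbamate
Product: 7 5-methoxy-3-(methoxymethoxy)-2-(trimethylsilyl)phenyl N-isopropylcarbamate, via N-silyl carbamate 4 (not isolated), via aryllithium 5 (not isolated), via doubly silylated carbamate 6 (not isolated)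
Conditions: TBSOTf (1.1 equiv), TMEDA, Et2O, 0 °C to rt; n-BuLi (2.2 equiv), TMEDA, −78 °C; Me3SiCl, −78 °C to rt; 10% aq citric acid
Reagents that add atoms: chlorotrimethylsilane, C[Si](C)(C)Cl
Why: directed ortho-metalation of the carbamate (N–H masked in the flask as the N-tert-butyldimethylsilyl derivative) should take place at the ring position flanked by the two best directing groups, carbamate and MOM ether, and the aryllithium is trapped by the chlorosilane.

**Step 4**
Reactants: 7 5-methoxy-3-(methoxymethoxy)-2-(trimethylsilyl)phenyl N-isopropylcarbamate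
Product: 11 3-methoxy-5-(methoxymethoxy)-2-(3-methylbut-2-en-1-yl)-6-(trimethylsilyl)phenyl N-isopropylcarbamate, via N-trimethylsilyl carbamate 8 (not isolated), via aryllithium 9 (not isolated), via N-silyl prenyl carbamate 10 (not isolated)
Conditions: Me3SiOTf (1.1 equiv), TMEDA, Et2O, 0 °C to rt; n-BuLi (2.2 equiv), TMEDA, −78 °C; CuBr·SMe2 (10 mol %), prenyl bromide, −78 °C to 0 °C; 10% aq citric acid
Reagents that add atoms: 1-bromo-3-methylbut-2-ene (prenyl bromide), CC(C)=CCBr
Why: second directed ortho-metalation, here with the N–H masked in the flask as the N-trimethylsilyl derivative (which falls off in the mild acidic work-up without harm to the aryl silane, the MOM ether or the prenyl group), in which silicon blocks the more acidic site so that the carbamate steers lithium to its other ortho position (between carbamate and methoxy), followed by copper-catalysed allylic substitution at the primary carbon of prenyl bromide (SN2 sense) to give the linear prenyl group.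

**Step 5**
Reactants: 11 3-methoxy-5-(methoxymethoxy)-2-(3-methylbut-2-en-1-yl)-6-(trimethylsilyl)phenyl N-isopropylcarbamate
Product: 13 3-methoxy-5-(methoxymethoxy)-2-(3-methylbut-2-en-1-yl)-6-(trimethylsilyl)phenyl trifluoromethanesulfonate, via phenol 12 (not isolated)
Conditions: Et2NH (1.3 equiv), DBU (1.5 equiv), MeCN, 40 °C; then PhNTf2 (1.5 equiv), rt
Reagents that add atoms: N-phenylbis(trifluoromethanesulfonimide), O=S(=O)(N(c1ccccc1)S(=O)(=O)C(F)(F)F)C(F)(F)F
Why: the N–H carbamate is cleaved by E1cB loss of isopropyl isocyanate (trapped by Et2NH), a path that is insensitive to the two ortho substituents, and the phenoxide is triflated in the same flask to give the 2-(trimethylsilyl)aryl triflate aryne precursor.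

**Step 6**
Reactants: 14 isovanillin (3-hydroxy-4-methoxybenzaldehyde)
Product: 15 4-methoxy-3-(methoxymethoxy)benzaldehyde
Conditions: MOMCl (1.3 equiv), i-Pr2NEt (1.5 equiv), CH2Cl2, 0 °C to rt
Reagents that add atoms: chloromethyl methyl ether, COCCl
Why: Williamson-type O-alkylation gives a phenol protecting group that withstands the aldol base and the fluoride of step 9 and falls in the final acid step.

**Step 7**
Reactants: 16 (5S,6S)-5,6-dimethoxy-5,6-dimethyl-1,4-dioxan-2-one; 15 4-methoxy-3-(methoxymethoxy)benzaldehyde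
Product: 19 (3R,5S,6S)-3-{(R)-hydroxy[4-methoxy-3-(methoxymethoxy)phenyl]methyl}-5,6-dimethoxy-5,6-dimethyl-1,4-dioxan-2-one, via lithium enolate 17 (not isolated), via lithium aldolate 18 (not isolated)
Conditions: LiN(SiMe3)2 (1.05 equiv), THF, −78 °C; then 15, −78 °C; AcOH quench at −78 °C
Reagents that add atoms: none
Why: lithium enolate aldol addition of the chiral glycolate lactone, in which the ring fixes the enolate geometry, the aldehyde should add on the face anti to the axial C5 methoxy group (3R), the closed Zimmerman–Traxler chair should give the anti (R) carbinol, and the cold quench forestalls retro-aldol equilibration.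

**Step 8**
Reactants: 19 (3R,5S,6S)-3-{(R)-hydroxy[4-methoxy-3-(methoxymethoxy)phenyl]methyl}-5,6-dimethoxy-5,6-dimethyl-1,4-dioxan-2-one
Product: 20 (3R,5S,6S)-5,6-dimethoxy-3-{(R)-[4-methoxy-3-(methoxymethoxy)phenyl][(trimethylsilyl)oxy]methyl}-5,6-dimethyl-1,4-dioxan-2-one
Conditions: Me3SiCl (1.3 equiv), imidazole (2 equiv), CH2Cl2, 0 °C to rt; filtration through Et3N-washed SiO2
Reagents that add atoms: chlorotrimethylsilane, C[Si](C)(C)Cl
Why: O-silylation of the secondary alcohol under neutral conditions removes the only O–H proton of the fragment and turns it into a fluoride-releasable alkoxide without touching either stereocenter.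

**Step 9**
Reactants: 13 3-methoxy-5-(methoxymethoxy)-2-(3-methylbut-2-en-1-yl)-6-(trimethylsilyl)phenyl trifluoromethanesulfonate; 20 (3R,5S,6S)-5,6-dimethoxy-3-{(R)-[4-methoxy-3-(methoxymethoxy)phenyl][(trimethylsilyl)oxy]methyl}-5,6-dimethyl-1,4-dioxan-2-one
Product: 23 (2R,3R)-7-methoxy-3-{[(2S)-2-methoxy-3-oxobutan-2-yl]oxy}-2-[4-methoxy-3-(methoxymethoxy)phenyl]-5-(methoxymethoxy)-8-(3-methylbut-2-en-1-yl)-2,3-dihydro-4H-chromen-4-one, via aryne 21 (not isolated), via potassium lactolate 22 (not isolated)
Conditions: 13 (1.3 equiv), KF (3 equiv), 18-crown-6 (3 equiv), THF, −20 °C to rt, fluoride added in portions; AcOH quench; SiO2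
Reagents that add atoms: none
Why: Proposed new method: fluoride strips the aryl silane of 13 (loss of triflate gives aryne 21) and the silyl ether of 20 alike, so that a proton-free alkoxide adds to C8a of the aryne and the aryl anion born at C4a attacks the lactone carbonyl, giving the hemiketal alkoxide 22, which on the acidic quench opens to the C4 ketone with loss of methanol. The closest known reaction type is the fluoride-triggered annulation of 2-(trimethylsilyl)aryl triflates with methyl salicylates to xanthones (O-arylation, then intramolecular acyl substitution), extended here from a phenoxide/aryl ester pair to a secondary alkoxide/lactone pair. Ring C closes by intermolecular C8a–O1 bond formation followed by 6-exo-trig attack of C4a on the carbonyl carbon, a formal [4+2] anionic annulation. No permanent stereocenter is created, since C2 and C3 come unchanged from 20 (the oxygen nucleophile reacts with retention) and the only new center, the hemiketal carbon of 22, is erased on opening. The step needs regioselectivity (oxygen to C8a, acyl to C4a), which the C5 methoxymethoxy group should secure by making the aryne carbon meta to it the electrophilic one and by stabilising the ortho anion, and it needs acylation to beat protonation, which the silyl ether pronucleophile (no O–H in the flask) and the reactive lactone should secure. As long as C4 rests as the alkoxide 22 the C3–H is not acidic, which should protect C3 from epimerisation and C2 from retro-oxa-Michael opening under the basic conditions.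

**Step 10**
Reactants: 23 (2R,3R)-7-methoxy-3-{[(2S)-2-methoxy-3-oxobutan-2-yl]oxy}-2-[4-methoxy-3-(methoxymethoxy)phenyl]-5-(methoxymethoxy)-8-(3-methylbut-2-en-1-yl)-2,3-dihydro-4H-chromen-4-one
Product: 24 (2R,3R)-3,5-dihydroxy-2-(3-hydroxy-4-methoxyphenyl)-7-methoxy-8-(3-methylbut-2-en-1-yl)-2,3-dihydro-4H-chromen-4-one
Conditions: HCl (1.25 M in MeOH), rt to 40 °C
Reagents that add atoms: none
Why: acid-catalysed acetal exchange with methanol should cleave both MOM ethers and the mixed ketal at O3 (the unit that is methanolysed in the usual unmasking of butane-2,3-diacetals), while the prenyl group, which has no free ortho phenol, and the trans C2/C3 arrangement, the thermodynamically preferred one, are left as they are.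

**Compound list**

1 | 5-methoxyresorcinol (5-methoxybenzene-1,3-diol) | COc1cc(O)cc(O)c1 | starting material
2 | 3-methoxy-5-(methoxymethoxy)phenol | COCOc1cc(O)cc(OC)c1 | intermediate
3 | 3-methoxy-5-(methoxymethoxy)phenyl N-isopropylcarbamate | COCOc1cc(OC)cc(OC(=O)NC(C)C)c1 | intermediate
4 | N-(tert-butyldimethylsilyl) derivative of 3, formed in the flask | COCOc1cc(OC)cc(OC(=O)N(C(C)C)[Si](C)(C)C(C)(C)C)c1 | intermediate
5 | aryllithium from 4, lithium between carbamate and MOM ether, formed in the flask | COCOc1cc(OC)cc(OC(=O)N(C(C)C)[Si](C)(C)C(C)(C)C)c1[Li] | intermediate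
6 | 5-methoxy-3-(methoxymethoxy)-2-(trimethylsilyl)phenyl N-(tert-butyldimethylsilyl)-N-isopropylcarbamate, formed in the flask | COCOc1cc(OC)cc(OC(=O)N(C(C)C)[Si](C)(C)C(C)(C)C)c1[Si](C)(C)C | intermediate
7 | 5-methoxy-3-(methoxymethoxy)-2-(trimethylsilyl)phenyl N-isopropylcarbamate | COCOc1cc(OC)cc(OC(=O)NC(C)C)c1[Si](C)(C)C | intermediate
8 | 5-methoxy-3-(methoxymethoxy)-2-(trimethylsilyl)phenyl N-isopropyl-N-(trimethylsilyl)carbamate, formed in the flask | COCOc1cc(OC)cc(OC(=O)N(C(C)C)[Si](C)(C)C)c1[Si](C)(C)C | intermediate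
9 | aryllithium from 8, lithium between carbamate and methoxy, formed in the flask | COCOc1cc(OC)c([Li])c(OC(=O)N(C(C)C)[Si](C)(C)C)c1[Si](C)(C)C | intermediate
10 | N-(trimethylsilyl) derivative of 11, formed in the flask | COCOc1cc(OC)c(CC=C(C)C)c(OC(=O)N(C(C)C)[Si](C)(C)C)c1[Si](C)(C)C | intermediate
11 | 3-methoxy-5-(methoxymethoxy)-2-(3-methylbut-2-en-1-yl)-6-(trimethylsilyl)phenyl N-isopropylcarbamate | COCOc1cc(OC)c(CC=C(C)C)c(OC(=O)NC(C)C)c1[Si](C)(C)C | intermediate
12 | 3-methoxy-5-(methoxymethoxy)-2-(3-methylbut-2-en-1-yl)-6-(trimethylsilyl)phenol, formed in the flask as its DBU salt | COCOc1cc(OC)c(CC=C(C)C)c(O)c1[Si](C)(C)C | intermediate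
13 | 3-methoxy-5-(methoxymethoxy)-2-(3-methylbut-2-en-1-yl)-6-(trimethylsilyl)phenyl trifluoromethanesulfonate | COCOc1cc(OC)c(CC=C(C)C)c(OS(=O)(=O)C(F)(F)F)c1[Si](C)(C)C | intermediate
14 | isovanillin (3-hydroxy-4-methoxybenzaldehyde) | COc1ccc(C=O)cc1O | starting material
15 | 4-methoxy-3-(methoxymethoxy)benzaldehyde | COCOc1cc(C=O)ccc1OC | intermediate
16 | (5S,6S)-5,6-dimethoxy-5,6-dimethyl-1,4-dioxan-2-one (butane-2,3-diacetal glycolate) | O=C1CO[C@](C)(OC)[C@@](C)(OC)O1 | starting material
17 | lithium enolate of 16, formed in the flask | [Li]OC1=CO[C@](C)(OC)[C@@](C)(OC)O1 | intermediate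
18 | lithium aldolate of 19, formed in the flask | O=C1[C@@H]([C@H](O[Li])c2ccc(OC)c(OCOC)c2)O[C@](C)(OC)[C@@](C)(OC)O1 | intermediate
19 | (3R,5S,6S)-3-{(R)-hydroxy[4-methoxy-3-(methoxymethoxy)phenyl]methyl}-5,6-dimethoxy-5,6-dimethyl-1,4-dioxan-2-one | O=C1[C@@H]([C@H](O)c2ccc(OC)c(OCOC)c2)O[C@](C)(OC)[C@@](C)(OC)O1 | intermediate
20 | (3R,5S,6S)-5,6-dimethoxy-3-{(R)-[4-methoxy-3-(methoxymethoxy)phenyl][(trimethylsilyl)oxy]methyl}-5,6-dimethyl-1,4-dioxan-2-one | O=C1[C@@H]([C@H](O[Si](C)(C)C)c2ccc(OC)c(OCOC)c2)O[C@](C)(OC)[C@@](C)(OC)O1 | intermediate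
21 | aryne: 1,2-didehydro-5-methoxy-3-(methoxymethoxy)-6-(3-methylbut-2-en-1-yl)benzene, formed in the flask | COCOC1=CC(OC)=C(CC=C(C)C)C#C1 | intermediate
22 | potassium lactolate: ring C closed, C4 held as the hemiketal alkoxide of the dioxane ring (configuration at C4 open), formed in the flask | COc1ccc([C@H]2Oc3c(CC=C(C)C)c(OC)cc(OCOC)c3C4([O-])O[C@](C)(OC)[C@@](C)(OC)O[C@H]24)cc1OCOC.[K+] | intermediate
23 | (2R,3R)-7-methoxy-3-{[(2S)-2-methoxy-3-oxobutan-2-yl]oxy}-2-[4-methoxy-3-(methoxymethoxy)phenyl]-5-(methoxymethoxy)-8-(3-methylbut-2-en-1-yl)-2,3-dihydro-4H-chromen-4-one | COc1ccc([C@H]2Oc3c(CC=C(C)C)c(OC)cc(OCOC)c3C(=O)[C@@H]2O[C@](C)(OC)C(C)=O)cc1OCOC | intermediate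
24 | (2R,3R)-3,5-dihydroxy-2-(3-hydroxy-4-methoxyphenyl)-7-methoxy-8-(3-methylbut-2-en-1-yl)-2,3-dihydro-4H-chromen-4-one | COc1ccc([C@H]2Oc3c(CC=C(C)C)c(OC)cc(O)c3C(=O)[C@@H]2O)cc1O | target

**Step count and risks**

Total step count: 10. Longest linear sequence: 7 steps (steps 1, 2, 3, 4, 5, 9, 10).

Steps most likely to fail:

1. Step 9 (proposed new method). The unmasked alkoxide may fragment by retro-aldol before it meets the aryne, the aryl anion may be protonated or silylated before it reaches the lactone, or the alkoxide may add at the other aryne carbon next to the MOM ether. The fallback uses known chemistry, sets out from 13 and 15 and comes back at 24.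
 - The aryne from 13 (CsF, THF, 125 °C, sealed tube) is intercepted by acetic acid in the known addition of carboxylic acids across arynes with 1,3-acyl shift. This gives 1-[2-hydroxy-4-methoxy-6-(methoxymethoxy)-3-(3-methylbut-2-en-1-yl)phenyl]ethan-1-one F1 with the same regiochemistry (oxygen meta to the MOM ether).
 - Claisen–Schmidt condensation of F1 with 15 (KOH, EtOH) gives the (E)-2'-hydroxychalcone F2. Silylation of the phenol (TBSOTf, 2,6-lutidine) gives the silyl ether F3.
 - Juliá–Colonna epoxidation (poly-L-leucine, urea–H2O2, DBU, THF) should give the (2R,3S)-epoxy ketone F4.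
 - Buffered TBAF/AcOH releases the phenol epoxide F5. In HCl/MeOH this should close by 6-endo opening at the benzylic carbon, with inversion, to the bis-MOM dihydroflavonol F6, and the same medium removes both MOM groups to give 24.

2. Step 4. Lithiation may take place at the ring position between the MOM ether and the methoxy group, the carbamoyl group may migrate to the ring (anionic ortho-Fries), or the allylic bromide may be attacked with transposition. The fallback avoids the second metalation, sets out from 7 and comes back at 12.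
 - Et2NH/DBU (MeCN, 40 °C) cleaves the carbamate to 5-methoxy-3-(methoxymethoxy)-2-(trimethylsilyl)phenol F7. Allyl bromide and K2CO3 in acetone give the allyl ether F8.
 - Aromatic Claisen rearrangement (N,N-diethylaniline, 180 °C) can end only at the one free ortho position and gives the 2-allylphenol F9.
 - Cross-metathesis with 2-methylbut-2-ene (second-generation Grubbs catalyst RuCl2(=CHPh)(PCy3)(H2IMes), CH2Cl2, 40 °C) gives phenol 12. This is triflated with PhNTf2 and DBU as in the second half of step 5, to reach 13.

3. Step 7. With the electron-rich aldehyde the aldol addition may become reversible and lose its anti selectivity, or the aldehyde face may be poorly differentiated. The fallback sets the carbinol center by reduction instead, sets out from the crude epimer mixture of 19 and comes back at 19 as one isomer.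
 - Dess–Martin periodinane (CH2Cl2, rt) converges all isomers to the β-keto lactone (5S,6S)-3-[4-methoxy-3-(methoxymethoxy)benzoyl]-5,6-dimethoxy-5,6-dimethyl-1,4-dioxan-2-one F10, whose C3 is labile and should settle equatorial.
 - Noyori asymmetric transfer hydrogenation under dynamic kinetic resolution (RuCl(p-cymene)[(S,S)-TsDPEN], HCO2H/Et3N, rt) should then give the (R)-carbinol 19. The catalyst antipode is chosen by the aryl ketone rule.

Further compounds
F1 | step 9 | 1-[2-hydroxy-4-methoxy-6-(methoxymethoxy)-3-(3-methylbut-2-en-1-yl)phenyl]ethan-1-one | CC(=O)c1c(OCOC)cc(OC)c(CC=C(C)C)c1O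
F2 | step 9 | (E)-1-[2-hydroxy-4-methoxy-6-(methoxymethoxy)-3-(3-methylbut-2-en-1-yl)phenyl]-3-[4-methoxy-3-(methoxymethoxy)phenyl]prop-2-en-1-one | COCOc1cc(/C=C/C(=O)c2c(OCOC)cc(OC)c(CC=C(C)C)c2O)ccc1OC
F3 | step 9 | (E)-1-[2-(tert-butyldimethylsilyloxy)-4-methoxy-6-(methoxymethoxy)-3-(3-methylbut-2-en-1-yl)phenyl]-3-[4-methoxy-3-(methoxymethoxy)phenyl]prop-2-en-1-one | COCOc1cc(/C=C/C(=O)c2c(OCOC)cc(OC)c(CC=C(C)C)c2O[Si](C)(C)C(C)(C)C)ccc1OC
F4 | step 9 | [2-(tert-butyldimethylsilyloxy)-4-methoxy-6-(methoxymethoxy)-3-(3-methylbut-2-en-1-yl)phenyl]{(2R,3S)-3-[4-methoxy-3-(methoxymethoxy)phenyl]oxiran-2-yl}methanone | O=C(c2c(OCOC)cc(OC)c(CC=C(C)C)c2O[Si](C)(C)C(C)(C)C)[C@@H]3O[C@H]3c4ccc(OC)c(OCOC)c4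
F5 | step 9 | [2-hydroxy-4-methoxy-6-(methoxymethoxy)-3-(3-methylbut-2-en-1-yl)phenyl]{(2R,3S)-3-[4-methoxy-3-(methoxymethoxy)phenyl]oxiran-2-yl}methanone | O=C(c2c(OCOC)cc(OC)c(CC=C(C)C)c2O)[C@@H]3O[C@H]3c4ccc(OC)c(OCOC)c4
F6 | step 9 | (2R,3R)-3-hydroxy-7-methoxy-2-[4-methoxy-3-(methoxymethoxy)phenyl]-5-(methoxymethoxy)-8-(3-methylbut-2-en-1-yl)-2,3-dihydro-4H-chromen-4-one | COc1ccc([C@H]2Oc3c(CC=C(C)C)c(OC)cc(OCOC)c3C(=O)[C@@H]2O)cc1OCOC
F7 | step 4 | 5-methoxy-3-(methoxymethoxy)-2-(trimethylsilyl)phenol | COCOc1cc(OC)cc(O)c1[Si](C)(C)C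
F8 | step 4 | [2-(allyloxy)-4-methoxy-6-(methoxymethoxy)phenyl]trimethylsilane | COCOc1cc(OC)cc(OCC=C)c1[Si](C)(C)C
F9 | step 4 | 2-allyl-3-methoxy-5-(methoxymethoxy)-6-(trimethylsilyl)phenol | COCOc1cc(OC)c(CC=C)c(O)c1[Si](C)(C)C
F10 | step 7 | (5S,6S)-3-[4-methoxy-3-(methoxymethoxy)benzoyl]-5,6-dimethoxy-5,6-dimethyl-1,4-dioxan-2-one | O=C1C(C(=O)c2ccc(OC)c(OCOC)c2)O[C@](C)(OC)[C@@](C)(OC)O1
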